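**Retrosynthetic overview**

- Numbering and feature: ring B is C5–C10 (C5 fusion CH, C8 CH–CH3, C9 C(CH3)(C11H2–quinone), C10 fusion C–CH3). Ring A is C1–C4 plus C5 and C10, and C4 carries =CH2. β is the face of the three methyl groups. The plan rests on the fusion bond C5–C10. With a temporary ketone at C6, C5 and C10 are the α- and β-carbons of a ring-B enone. The ring-A bonds C10–C1 (α) and C5–C4 (β) lie on opposite faces, so the trans fusion equals an anti double addition across C5=C10.
- Late disconnections: hydroxy-methoxy-quinone ⇒ 2,3,5,6-tetramethoxyaryl group. The C11–aryl bond ⇒ aryllithium plus C11 aldehyde, followed by radical deoxygenation. C4=CH2 ⇒ C4 ketone ⇒ C4 carbinol.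
- Ring A ⇒ ring-closing metathesis (C2=C3) of a C10-allyl/C5-(1-silyloxyallyl)cyclohexanone. The C6 carbonyl is deleted afterwards through its Δ6 enol triflate.
- C1–C10 and C4–C5 ⇒ allyltrimethylsilane + acrolein + enone 10. Enone 10 ⇒ (S)-3-methylcyclohexanone by dehydrogenation, two α'-alkylations (CH3, then CH2OBn) and CH3Li addition with oxidative transposition.
- Ring order: ring B is bought (1), ring A closes in step 9, and the quinone ring arrives as an arene in step 14 and is unveiled in steps 20–22.

Key step: step 7

Assumption: (S)-3-methylcyclohexanone (1) is bought enantiopure. Centres that are erased later (C1 of 9, C4 of 14–29, C11 of 25–27) are drawn as the expected epimer or left open, and they have no bearing on the target.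

**Step 1**
Reactants: 1 (S)-3-methylcyclohexan-1-one
Product: 2 {[(5S)-5-methylcyclohex-1-en-1-yl]oxy}trimethylsilane
Conditions: LiN(iPr)2, Me3SiCl (present from the start), THF, −78 °C
Reagents that add atoms: chlorotrimethylsilane, C[Si](C)(C)Cl
Why: Kinetic enolisation by the bulky amide with internal silyl quench (silyl enol ether formation) should take a proton from the ring CH2 remote from the methyl-bearing carbon, the stereocentre (future C8) is untouched, and any regioisomeric enol ether ends after step 2 as achiral 3-methylcyclohex-2-enone, which is removed there.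

**Step 2**
Reactants: 2 {[(5S)-5-methylcyclohex-1-en-1-yl]oxy}trimethylsilane
Product: 3 (5S)-5-methylcyclohex-2-en-1-one
Conditions: Pd(OAc)2 (10 mol %), O2 (1 atm), DMSO, rt
Reagents that add atoms: none
Why: Saegusa–Ito dehydrogenation in its aerobic catalytic form, in which the oxa-π-allylpalladium species born from the silyl enol ether loses a β-hydride, places the alkene exactly where the enol ether stood and leaves the remote stereocentre alone.

**Step 3**
Reactants: 3 (5S)-5-methylcyclohex-2-en-1-one
Product: 5 (5S,6R)-5,6-dimethylcyclohex-2-en-1-one (trans), via lithium dienolate 4 (not isolated)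
Conditions: LiN(iPr)2, THF, −78 °C; then MeI, −78 → −20 °C
Reagents that add atoms: iodomethane, CI
Why: Kinetic α'-deprotonation of a cyclohexenone gives the cross-conjugated dienolate 4, whose methylation (enolate alkylation) should occur anti to the neighbouring methyl group, and the new centre is flattened again in step 4, so its configuration is of no consequence.

**Step 4**
Reactants: 5 (5S,6R)-5,6-dimethylcyclohex-2-en-1-one; 6 benzyl chloromethyl ether
Product: 8 (5S,6S)-6-[(benzyloxy)methyl]-5,6-dimethylcyclohex-2-en-1-one, via lithium dienolate 7 (not isolated)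
Conditions: LiN(iPr)2, THF, −78 → 0 °C; then 6, THF–DMPU, −78 → −20 °C
Reagents that add atoms: benzyl chloromethyl ether 6, ClCOCc1ccccc1
Why: Second α'-alkylation of a 5-substituted cyclohexenone (the pattern familiar from 6-alkylcarvones): in the flat dienolate 7 allylic strain with the C6 methyl turns the C5 methyl pseudoaxial, so the electrophile is taken up on the opposite face and the new quaternary centre (future C9) carries CH2OBn trans and CH3 cis to the future C8 methyl.

**Step 5**
Reactants: 8 (5S,6S)-6-[(benzyloxy)methyl]-5,6-dimethylcyclohex-2-en-1-one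
Product: 9 (5S,6S)-6-[(benzyloxy)methyl]-1,5,6-trimethylcyclohex-2-en-1-ol (both C1 epimers)
Conditions: MeLi, Et2O, −78 °C; H2O
Reagents that add atoms: methyllithium, [Li]C
Why: The small, hard organolithium adds 1,2 to the enone carbonyl even beside a quaternary carbon, and both carbinol epimers converge in step 6.

**Step 6**
Reactants: 9 (5S,6S)-6-[(benzyloxy)methyl]-1,5,6-trimethylcyclohex-2-en-1-ol
Product: 10 (4R,5S)-4-[(benzyloxy)methyl]-3,4,5-trimethylcyclohex-2-en-1-one
Conditions: pyridinium chlorochromate C5H5NH[CrO3Cl], 4 Å sieves, CH2Cl2, rt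
Reagents that add atoms: pyridinium chlorochromate (delivers the carbonyl oxygen), [O-][Cr](=O)(=O)Cl.c1cc[nH+]cc1
Why: Babler–Dauben oxidative transposition, in which the tertiary allylic chromate ester shifts [3,3] to the unhindered secondary terminus and is oxidised there, moves the carbonyl to C6 and leaves C5=C10 with the methyl on C10, while C8 and C9 take no part.

**Step 7**
Reactants: 10 (4R,5S)-4-[(benzyloxy)methyl]-3,4,5-trimethylcyclohex-2-en-1-one; 11 allyltrimethylsilane; 12 acrolein
Product: 14 (2R,3S,4R,5S)-4-[(benzyloxy)methyl]-2-[(1R)-1-hydroxyprop-2-en-1-yl]-3,4,5-trimethyl-3-(prop-2-en-1-yl)cyclohexan-1-one, via trichlorotitanium enolate 13 (not isolated)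
Conditions: TiCl4, 11 (small excess), CH2Cl2, −78 → −40 °C; then 12 (excess), −78 °C; cold H2O quench
Reagents that add atoms: allyltrimethylsilane 11, C=CC[Si](C)(C)C; acrolein 12, C=CC=O
Why: TiCl4 binds the C6 carbonyl and the allylsilane attacks C10 through its γ-carbon (Hosomi–Sakurai conjugate allylation, the β-silyl cation collapsing to Me3SiCl), which leaves the regiodefined enolate 13, and this adds at C5 to titanium-activated acrolein, the whole being the known three-component allylsilane/enone/aldehyde coupling of β,β-disubstituted enones. No ring closes; the step forms C1–C10 and C4–C5. C10 is set by the stereoelectronically favoured axial attack on the half-chair that keeps the C8 methyl equatorial and hence the cis C9 methyl pseudoaxial: the axial path lies on the α face, anti to that C9 methyl and trans to the C8 methyl, so C1 ends cis to C11. C5 is set because the freshly installed pseudoaxial allyl group on the adjacent carbon screens the α face of 13 and β attack is also the axial, chair-forming path, in line with 4,4-disubstituted cyclohexenones, which give trans-2,3 products despite a syn-axial C4 substituent; C4 is drawn as the anti aldol expected from a closed transition state of the ring (E)-enolate and is erased in step 18. The step needs 1,4- rather than 1,2-allylation (soft allylsilane on a Lewis-acid-bound enone), aldolisation at C5 rather than C7 (the enolate is used as it is born, without proton exchange) and 1,2-addition to acrolein (titanium-bound aldehyde). The cold quench keeps the kinetically formed 5β substituent, which is the less stable epimer, from equilibrating by enolisation or retro-aldol cleavage.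

**Step 8**
Reactants: 14 aldol adduct
Product: 15 tert-butyldimethylsilyl ether of 14 at the C4 oxygen
Conditions: t-BuMe2SiOTf, 2,6-lutidine, CH2Cl2, −78 → 0 °C
Reagents that add atoms: tert-butyldimethylsilyl trifluoromethanesulfonate, CC(C)(C)[Si](C)(C)OS(=O)(=O)C(F)(F)F
Why: O-Silylation with the silyl triflate and a hindered pyridine is fast at low temperature and too weakly basic to provoke retro-aldol cleavage or C5 epimerisation of the β-hydroxy ketone.

**Step 9**
Reactants: 15 silyl ether
Product: 16 trans-octalone (C2=C3; 4α-OSi(t-Bu)Me2; 6-oxo; 5α-H; 8β-CH3; 9β-CH3; 9α-CH2OBn; 10β-CH3)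
Conditions: second-generation Grubbs catalyst (H2IMes)(PCy3)Cl2Ru=CHPh (5 mol %), CH2Cl2 (dilute), 40 °C
Reagents that add atoms: none
Why: Ring-closing metathesis of the two monosubstituted alkenes closes ring A as a cyclohexene with loss of ethene, and since only the ring-B chair with C1 and C4 both equatorial can cyclise, the anti relationship of step 7 becomes the trans ring fusion.

**Step 10**
Reactants: 16 trans-octalone
Product: 18 Δ6 enol triflate (C6–OSO2CF3; C6=C7; otherwise as 16), via potassium enolate 17 (not isolated)
Conditions: KN(SiMe3)2, THF, −78 °C (16 added to the base); then N-(5-chloropyridin-2-yl)bis(trifluoromethanesulfonimide), −78 °C; H2O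
Reagents that add atoms: N-(5-chloropyridin-2-yl)bis(trifluoromethanesulfonimide), FC(F)(F)S(=O)(=O)N(c1ccc(Cl)cn1)S(=O)(=O)C(F)(F)F
Why: Kinetic deprotonation at the C7 methylene rather than at the tertiary C5–H followed by O-sulfonylation (enol triflate formation) removes the carbonyl without ever enolising C5 or eliminating the β-silyloxy group, and it avoids carbonyl addition chemistry, which would suffer under the syn-axial C8 and C10 methyl groups.

**Step 11**
Reactants: 18 enol triflate
Product: 19 trans-hexalin diene (C2=C3 and C6=C7; 4α-OSi(t-Bu)Me2; 9α-CH2OBn)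
Conditions: Pd(OAc)2 (5 mol %), PPh3, HCO2H, Et3N, DMF, 60 °C
Reagents that add atoms: none
Why: Palladium-catalysed formate reduction of an enol triflate (oxidative addition to zerovalent palladium, decarboxylation of formate to a palladium hydride, reductive elimination) replaces C6–O by C6–H under mild, non-epimerising conditions.

**Step 12**
Reactants: 19 diene
Product: 21 trans-decalin primary alcohol (C11–OH; 4α-OSi(t-Bu)Me2), via saturated benzyl ether 20 (not isolated)
Conditions: H2, PtO2, EtOAc, rt; then Pd(OH)2/C and EtOH added, H2, rt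
Reagents that add atoms: none
Why: Catalytic hydrogenation on platinum, which migrates double bonds far less than palladium, first saturates both disubstituted alkenes so that the allylic C5–H and C8–H centres are not scrambled, and the palladium catalyst added afterwards cleaves the benzyl ether by hydrogenolysis, no new stereocentre being formed.

**Step 13**
Reactants: 21 primary alcohol
Product: 22 C11 aldehyde (9α-CHO; 4α-OSi(t-Bu)Me2)
Conditions: Dess–Martin periodinane, CH2Cl2, rt
Reagents that add atoms: none
Why: Dess–Martin oxidation of the neopentyl alcohol stops at the aldehyde, which has no α-hydrogen and cannot epimerise.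

**Step 14**
Reactants: 22 C11 aldehyde; 23 1,2,4,5-tetramethoxybenzene
Product: 25 C11 aryl carbinol (C11 bears OH and 2,3,5,6-tetramethoxyphenyl; both C11 epimers), via aryllithium 24 (not isolated)
Conditions: 23, n-BuLi, THF, 0 °C → rt; then 22, −78 → 0 °C; H2O
Reagents that add atoms: 1,2,4,5-tetramethoxybenzene 23, COc1cc(OC)c(OC)cc1OC
Why: Directed ortho-lithiation between two methoxy groups gives 24, which adds 1,2 to the non-enolisable aldehyde, and the new C11 carbinol centre is removed in step 16.

**Step 15**
Reactants: 25 aryl carbinol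
Product: 27 O-(C11) S-methyl dithiocarbonate of 25, via sodium xanthate 26 (not isolated)
Conditions: NaH, CS2, THF, 0 °C → rt; then MeI
Reagents that add atoms: carbon disulfide, S=C=S; iodomethane, CI
Why: Xanthate formation works at crowded carbinols because the alkoxide only has to reach the small, linear CS2, after which the dithiocarbonate salt 26 is S-methylated.

**Step 16**
Reactants: 27 xanthate
Product: 28 C11H2–aryl decalin (2,3,5,6-tetramethoxybenzyl on C9α; 4α-OSi(t-Bu)Me2)
Conditions: Bu3SnH, AIBN (cat.), toluene, 110 °C
Reagents that add atoms: none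
Why: Barton–McCombie deoxygenation (stannyl radical addition to C=S, β-scission to the benzylic C11 radical, hydrogen transfer from Bu3SnH) is chosen because a radical, unlike a cation, cannot trigger Wagner–Meerwein shifts from the adjacent quaternary C9.

**Step 17**
Reactants: 28 silyl ether
Product: 29 C4 alcohol (4α-OH)
Conditions: Bu4NF, THF, 50 °C; H2O
Reagents that add atoms: none
Why: Fluoride-driven Si–O cleavage frees the C4 hydroxyl, and nothing else in 28 responds to fluoride or mild base.

**Step 18**
Reactants: 29 C4 alcohol
Product: 30 C4 ketone (trans-decalone; 5α-H retained)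
Conditions: Dess–Martin periodinane, NaHCO3, CH2Cl2, 0 °C
Reagents that add atoms: none
Why: Buffered Dess–Martin oxidation is neutral and fast, so the C5–H next to the new ketone, whose epimerisation to the cis-decalone would relieve the syn-diaxial C8/C10 methyl strain, should stay in place.

**Step 19**
Reactants: 30 C4 ketone
Product: 31 C4 exocyclic methylene compound (tetramethoxyaryl form of the target)
Conditions: Zn, CH2Br2, TiCl4, THF (reagent aged at 5 °C); then 30, CH2Cl2, 0 °C → rt
Reagents that add atoms: dibromomethane, BrCBr
Why: Takai–Lombardo methylenation uses a gem-dimetallic reagent that is nucleophilic but practically non-basic, so enolisable and epimerisable ketones are converted into methylene compounds without disturbing the α-centre, which a phosphorus ylide would endanger.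

**Step 20**
Reactants: 31 tetramethoxyarene
Product: 32 2,5-dimethoxy-3-(C11)-1,4-benzoquinone
Conditions: (NH4)2Ce(NO3)6, MeCN–H2O, 0 °C
Reagents that add atoms: water, O
Why: Oxidative demethylation by tetravalent cerium (two one-electron oxidations with attack of water at a para pair of methoxy-bearing carbons) gives the dimethoxy-para-quinone, the two possible para pairs being equivalent by the symmetry of the arene and the isolated 1,1-disubstituted alkene being left alone.

**Step 21**
Reactants: 32 dimethoxyquinone
Product: 33 2,5-dihydroxy-3-(C11)-1,4-benzoquinone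
Conditions: NaOH (2 M aq), EtOH, 70 °C; then cold dilute HCl
Reagents that add atoms: sodium hydroxide, [Na+].[OH-]
Why: Each methoxy group is a vinylogous ester and is exchanged for hydroxide by conjugate addition–elimination, the stable dianion shields the ring from further attack, and base leaves the exocyclic alkene in place where acidic demethylation could move it into the ring.

**Step 22**
Reactants: 33 dihydroxyquinone
Product: 34 target, 2-hydroxy-5-methoxy-3-{[(1R,2S,4aS,8aS)-1,2,8a-trimethyl-5-methylidenedecahydronaphthalen-1-yl]methyl}cyclohexa-2,5-diene-1,4-dione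
Conditions: Me3SiCHN2 (1.0 equiv), toluene–MeOH, 0 °C
Reagents that add atoms: (trimethylsilyl)diazomethane, C[Si](C)(C)C=[N+]=[N-]
Why: O-Methylation of a vinylogous acid by a diazoalkane should pick the acid unit that flanks the ring C–H, because both oxygens of the other unit are shielded by the neopentyl C11 substituent, and any doubly methylated material is 32 and returns to step 21.

**Compound list**

1 | (S)-3-methylcyclohexan-1-one | C[C@H]1CCCC(=O)C1 | starting material
2 | {[(5S)-5-methylcyclohex-1-en-1-yl]oxy}trimethylsilane | C[C@H]1CCC=C(O[Si](C)(C)C)C1 | intermediate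
3 | (5S)-5-methylcyclohex-2-en-1-one | C[C@H]1CC=CC(=O)C1 | intermediate
4 | lithium cross-conjugated dienolate of 3 | C[C@H]1CC=CC(O[Li])=C1 | intermediate
5 | (5S,6R)-5,6-dimethylcyclohex-2-en-1-one | C[C@H]1CC=CC(=O)[C@@H]1C | intermediate
6 | benzyl chloromethyl ether | ClCOCc1ccccc1 | starting material
7 | lithium cross-conjugated dienolate of 5 | C[C@H]1CC=CC(O[Li])=C1C | intermediate
8 | (5S,6S)-6-[(benzyloxy)methyl]-5,6-dimethylcyclohex-2-en-1-one | C[C@H]1CC=CC(=O)[C@]1(C)COCc1ccccc1 | intermediate
9 | (5S,6S)-6-[(benzyloxy)methyl]-1,5,6-trimethylcyclohex-2-en-1-ol (C1 epimers) | C[C@H]1CC=CC(C)(O)[C@]1(C)COCc1ccccc1 | intermediate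
10 | (4R,5S)-4-[(benzyloxy)methyl]-3,4,5-trimethylcyclohex-2-en-1-one | C[C@H]1CC(=O)C=C(C)[C@]1(C)COCc1ccccc1 | intermediate
11 | allyltrimethylsilane | C=CC[Si](C)(C)C | starting material
12 | acrolein | C=CC=O | starting material
13 | trichlorotitanium enolate (C6–OTiCl3, C5=C6, 10α-allyl) | C[C@H]1CC(O[Ti](Cl)(Cl)Cl)=C[C@](C)(CC=C)[C@]1(C)COCc1ccccc1 | intermediate
14 | C10-allyl C5-(1-hydroxyallyl) cyclohexanone (name in step 7) | C[C@H]1CC(=O)[C@@H]([C@H](O)C=C)[C@](C)(CC=C)[C@]1(C)COCc1ccccc1 | intermediate
15 | C4 tert-butyldimethylsilyl ether of 14 | C[C@H]1CC(=O)[C@@H]([C@H](O[Si](C)(C)C(C)(C)C)C=C)[C@](C)(CC=C)[C@]1(C)COCc1ccccc1 | intermediate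
16 | trans-octalone, C2=C3, 6-oxo | C[C@H]1CC(=O)[C@H]2[C@H](O[Si](C)(C)C(C)(C)C)C=CC[C@]2(C)[C@]1(C)COCc1ccccc1 | intermediate
17 | potassium Δ6 enolate of 16 | C[C@H]1C=C(O[K])[C@H]2[C@H](O[Si](C)(C)C(C)(C)C)C=CC[C@]2(C)[C@]1(C)COCc1ccccc1 | intermediate
18 | Δ6 enol triflate | C[C@H]1C=C(OS(=O)(=O)C(F)(F)F)[C@H]2[C@H](O[Si](C)(C)C(C)(C)C)C=CC[C@]2(C)[C@]1(C)COCc1ccccc1 | intermediate
19 | Δ2,Δ6 diene | C[C@H]1C=C[C@H]2[C@H](O[Si](C)(C)C(C)(C)C)C=CC[C@]2(C)[C@]1(C)COCc1ccccc1 | intermediate
20 | saturated trans-decalin benzyl ether | C[C@H]1CC[C@H]2[C@H](O[Si](C)(C)C(C)(C)C)CCC[C@]2(C)[C@]1(C)COCc1ccccc1 | intermediate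
21 | C11 primary alcohol | C[C@H]1CC[C@H]2[C@H](O[Si](C)(C)C(C)(C)C)CCC[C@]2(C)[C@]1(C)CO | intermediate
22 | C11 aldehyde | C[C@H]1CC[C@H]2[C@H](O[Si](C)(C)C(C)(C)C)CCC[C@]2(C)[C@]1(C)C=O | intermediate
23 | 1,2,4,5-tetramethoxybenzene | COc1cc(OC)c(OC)cc1OC | starting material
24 | 2,3,5,6-tetramethoxyphenyllithium | [Li]c1c(OC)c(OC)cc(OC)c1OC | intermediate
25 | C11 aryl carbinol (C11 epimers) | C[C@H]1CC[C@H]2[C@H](O[Si](C)(C)C(C)(C)C)CCC[C@]2(C)[C@]1(C)C(O)c1c(OC)c(OC)cc(OC)c1OC | intermediate
26 | sodium O-(C11) dithiocarbonate | C[C@H]1CC[C@H]2[C@H](O[Si](C)(C)C(C)(C)C)CCC[C@]2(C)[C@]1(C)C(OC(=S)[S-])c1c(OC)c(OC)cc(OC)c1OC.[Na+] | intermediate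
27 | O-(C11) S-methyl dithiocarbonate | C[C@H]1CC[C@H]2[C@H](O[Si](C)(C)C(C)(C)C)CCC[C@]2(C)[C@]1(C)C(OC(=S)SC)c1c(OC)c(OC)cc(OC)c1OC | intermediate
28 | C11H2–aryl decalin, 4α-silyl ether | C[C@H]1CC[C@H]2[C@H](O[Si](C)(C)C(C)(C)C)CCC[C@]2(C)[C@]1(C)Cc1c(OC)c(OC)cc(OC)c1OC | intermediate
29 | C4 alcohol | C[C@H]1CC[C@H]2[C@H](O)CCC[C@]2(C)[C@]1(C)Cc1c(OC)c(OC)cc(OC)c1OC | intermediate
30 | C4 ketone | C[C@H]1CC[C@H]2C(=O)CCC[C@]2(C)[C@]1(C)Cc1c(OC)c(OC)cc(OC)c1OC | intermediate
31 | C4 methylene tetramethoxyarene | C[C@H]1CC[C@H]2C(=C)CCC[C@]2(C)[C@]1(C)Cc1c(OC)c(OC)cc(OC)c1OC | intermediate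
32 | dimethoxyquinone | C[C@H]1CC[C@H]2C(=C)CCC[C@]2(C)[C@]1(C)CC1=C(OC)C(=O)C=C(OC)C1=O | intermediate
33 | dihydroxyquinone | C[C@H]1CC[C@H]2C(=C)CCC[C@]2(C)[C@]1(C)CC1=C(O)C(=O)C=C(O)C1=O | intermediate
34 | CNP0109104.1 | C=C1CCC[C@@]2(C)[C@H]1CC[C@H](C)[C@@]2(C)CC1=C(O)C(=O)C=C(OC)C1=O | target

**Step count**

Total steps: 22. Longest linear sequence: 22 steps (1 → 34). Arene 23 enters in step 14 without steps of its own.

**Steps most likely to fail**

Step 7.
- What may go wrong: bond formation at C10 beside the fully substituted C9 may be too slow at temperatures where TiCl4 still spares the benzyl ether. Protodesilylation of 11 or direct allylation of acrolein could then take over. The facial preference at C5 may also erode, because the β face carries the syn-axial C9 methyl.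
- Fallback, from 10 back to 14: allylmagnesium bromide with CeCl3 (THF, −78 °C) should add 1,2 to C6 along the axial α path to give the tertiary bis-allylic alcohol F1.
- KH and 18-crown-6 (THF, 0 °C → rt) should then start an anionic oxy-Cope rearrangement. This intramolecular suprafacial [3,3] shift carries the allyl group from C6 to C10 on the same α face. It is far less sensitive to crowding than a bimolecular attack, and it gives the regiodefined potassium enolate F2.
- Acrolein 12 at −78 °C and a cold quench lead to 14.

Step 14.
- What may go wrong: the doubly ortho-substituted aryllithium may add only sluggishly to an axial aldehyde flanked by the quaternary C9 and C10. The nucleophile would then decay before the C11–aryl bond forms.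
- Fallback, from 21 back to 28, bypassing steps 13–16: Appel-type iodination (I2, PPh3, imidazole, toluene, 110 °C) should give the neopentyl iodide F3. This displacement is slow but has no elimination pathway, since C9 bears no hydrogen.
- LiCl-assisted zinc insertion (Zn, LiCl, THF, 50 °C) gives the alkylzinc iodide F4, which cannot undergo β-hydride elimination.
- Quenching aryllithium 24 with I2 gives 3-iodo-1,2,4,5-tetramethoxybenzene F5.
- Negishi coupling of F4 with F5 (Pd2(dba)3, 2-dicyclohexylphosphino-2',6'-dimethoxybiphenyl, THF, 60 °C) forms the C11–aryl bond directly at the CH2 level and gives 28.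

Step 19.
- What may go wrong: the hindered C4 carbonyl may react slowly. Lewis-acid-mediated enolisation would then have time to epimerise C5 toward the more stable cis fusion.
- Fallback, from 30 back to 31: a Peterson olefination in two stages. Me3SiCH2Li premixed with CeCl3 (THF, −78 °C) is a weakly basic nucleophile that adds faster than it enolises, and it should give the β-hydroxysilane F6.
- KH (THF, 0 °C) then eliminates silanolate regiospecifically to the exocyclic methylene compound 31. The C4 configuration of the adduct is irrelevant for a terminal alkene.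

**Further compounds**

F1 | step 7 | (1-allyl tertiary alcohol) 6α-allyl-6β-hydroxy derivative of 10, C5=C10 retained | C[C@H]1C[C@](O)(CC=C)C=C(C)[C@]1(C)COCc1ccccc1
F2 | step 7 | potassium enolate (C6–OK, C5=C6, 10α-allyl) | C[C@H]1CC(O[K])=C[C@](C)(CC=C)[C@]1(C)COCc1ccccc1
F3 | step 14 | C11 neopentyl iodide | C[C@H]1CC[C@H]2[C@H](O[Si](C)(C)C(C)(C)C)CCC[C@]2(C)[C@]1(C)CI
F4 | step 14 | C11 alkylzinc iodide | C[C@H]1CC[C@H]2[C@H](O[Si](C)(C)C(C)(C)C)CCC[C@]2(C)[C@]1(C)C[Zn]I
F5 | step 14 | 3-iodo-1,2,4,5-tetramethoxybenzene | COc1cc(OC)c(OC)c(I)c1OC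
F6 | step 19 | C4 β-hydroxysilane (C4 bears OH and CH2SiMe3; C4 epimers) | C[C@H]1CC[C@H]2C(O)(C[Si](C)(C)C)CCC[C@]2(C)[C@]1(C)Cc1c(OC)c(OC)cc(OC)c1OC
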